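**Plan**

- Retrosynthesis: remove the 4'-O-allyl group, then cut O1–C2 and C2–C3 of ring C (C2 comes from DMF dimethyl acetal), then cut C4a–C8a of ring A. This unfolds ring A into an open C4–C8a chain whose C8a is the carbonyl of a γ-lactone.
- Enabling feature: ring A carries oxygen on C5, C7 and C8a (1,3,5) and the C4 carbonyl on C4a, i.e. an acylphloroglucinol, the folding pattern of a 3,5,7-tricarbonyl chain. The carbinol oxygen of the C8 side chain is γ to C8a, so C8a, C8 and the carbinol can be held as one butyrolactone.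
- The chain is cut at C7–C8 (lactone enolate + acid chloride) and at C4–C4a (dianion + Weinreb amide). C5–C7 with the OMe and prenyl groups come from methyl acetoacetate.
- Forward: three fragments (enol-ether acid 5, lactone 9, amide 14) are joined C7–C8, then C4a–C4; ring A closes in step 10, ring C in step 11; deallylation ends the route.
- Stereochemistry: the one stereocentre (R carbinol) is bought as (R)-5-oxotetrahydrofuran-2-carboxylic acid; no bond to it is made or broken anywhere in the route.

Key step: step 10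

Remark: atom labels C2–C8a are the chromenone numbers of the target. Enol ethers 4, 5, 10, 11 and 15 are drawn E (C4a cis to C7); a Z fraction can be carried along, because the geometry is lost in the delocalised anions of steps 9 and 10. Compounds 3, 11, 15 and 16 are epimer mixtures at a carbon that later becomes sp2 (C6 or C8).

**Step 1**
Reactants: 1 methyl acetoacetate; 2 prenyl bromide
Product: 3 methyl 2-acetyl-5-methylhex-4-enoate (racemic)
Conditions: K2CO3, acetone, reflux (1 in slight excess)
Reagents that add atoms: none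
Why: SN2 C-alkylation of the β-keto ester enolate by the allylic bromide (acetoacetic ester alkylation); the excess of 1 should suppress double prenylation.

**Step 2**
Reactants: 3
Product: 4 methyl (2E)-3-methoxy-2-(3-methylbut-2-en-1-yl)but-2-enoate
Conditions: KOt-Bu, DMPU, 0 °C; Me2SO4, 0 °C → rt
Reagents that add atoms: dimethyl sulfate, COS(=O)(=O)OC
Why: O-alkylation of the free potassium enolate of an α-substituted β-keto ester by a hard electrophile in a dipolar aprotic medium; the extended enolate should give mainly the E enol ether.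

**Step 3**
Reactants: 4
Product: 5 (2E)-3-methoxy-2-(3-methylbut-2-en-1-yl)but-2-enoic acid
Conditions: KOH, MeOH–H2O, 60 °C; then cold 1 M HCl to pH 3–4
Reagents that add atoms: potassium hydroxide (KOH), [K+].[OH-]
Why: Saponification of the vinylogous carbonate ester; the enol ether is stable to base and should survive a brief cold acidification.

**Step 4**
Reactants: 6 (R)-5-oxotetrahydrofuran-2-carboxylic acid
Product: 8 (5R)-5-acetyldihydrofuran-2(3H)-one, via acid chloride 7 (not isolated)
Conditions: (COCl)2, DMF (cat.), CH2Cl2, 0 °C → rt; evaporate; MeMgBr (1.0 equiv), CuI (10 mol %), THF, −78 °C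
Reagents that add atoms: methylmagnesium bromide (MeMgBr), C[Mg]Br
Why: Acid chloride formation followed by copper-catalysed acylation of the Grignard reagent, which at −78 °C should stop at the ketone and spare the lactone; the stereocentre is not involved.

**Step 5**
Reactants: 8
Product: 9 (5R)-5-(prop-1-en-2-yl)dihydrofuran-2(3H)-one
Conditions: Zn, CH2Br2, TiCl4, THF (pre-formed reagent); 8, CH2Cl2, 0 °C → rt
Reagents that add atoms: dibromomethane, BrCBr
Why: Takai–Lombardo methylenation; the non-basic zinc/titanium reagent olefinates ketones but not lactones and should not enolise the adjacent stereocentre.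

**Step 6**
Reactants: 5; 9 (2.0 equiv)
Product: 11 (5R)-3-[(2E)-3-methoxy-2-(3-methylbut-2-en-1-yl)but-2-enoyl]-5-(prop-1-en-2-yl)dihydrofuran-2(3H)-one, via acid chloride 10 (not isolated)
Conditions: 5, Me2C=C(Cl)NMe2, CH2Cl2, 0 °C → rt; separately 9, LiN(SiMe3)2 (2.0 equiv), THF, −78 °C; add 10, −78 °C; aq. NH4Cl
Reagents that add atoms: none
Why: Crossed Claisen-type C-acylation of the lactone lithium enolate by an acid chloride made under neutral conditions (Ghosez reagent, so prenyl group and enol ether see no HCl); the second equivalent of enolate stores 11 as its enolate, and the surplus 9 is recovered.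

**Step 7**
Reactants: 12 4-hydroxyphenylacetic acid
Product: 13 allyl [4-(allyloxy)phenyl]acetate
Conditions: allyl bromide (2.5 equiv), K2CO3, DMF, 50 °C
Reagents that add atoms: allyl bromide, C=CCBr
Why: Williamson etherification of the phenol and alkylation of the carboxylate in one operation; the allyl ether is chosen because it survives strong base and methoxide.

**Step 8**
Reactants: 13
Product: 14 2-[4-(allyloxy)phenyl]-N-methoxy-N-methylacetamide
Conditions: MeNH(OMe)·HCl, i-PrMgCl, THF, −20 → 0 °C
Reagents that add atoms: N,O-dimethylhydroxylamine hydrochloride, CNOC.Cl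
Why: Aminolysis of the ester by the chloromagnesium amide of N,O-dimethylhydroxylamine (Weinreb amide formation from esters).

**Step 9**
Reactants: 11; 14
Product: 15 (5R)-3-{(2E)-6-[4-(allyloxy)phenyl]-3-methoxy-2-(3-methylbut-2-en-1-yl)-5-oxohex-2-enoyl}-5-(prop-1-en-2-yl)dihydrofuran-2(3H)-one
Conditions: LiN(i-Pr)2 (2.3 equiv), THF, −78 → −30 °C; 14, −78 → 0 °C; aq. NH4Cl; quick filtration through Et3N-washed silica
Reagents that add atoms: none
Why: Polyanion γ-acylation: the first equivalent of base forms the β-keto lactone enolate, the second removes a proton from the C5 methyl group (vinylogous to the C7 carbonyl and the only other acidic site), and this terminal carbanion attacks the Weinreb amide, whose chelated tetrahedral adduct prevents over-addition and keeps the acidic product out of the base until the quench.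

**Step 10**
Reactants: 15
Product: 17 2-[4-(allyloxy)phenyl]-1-{2,4-dihydroxy-3-[(2R)-2-hydroxy-3-methylbut-3-en-1-yl]-6-methoxy-5-(3-methylbut-2-en-1-yl)phenyl}ethanone, via ring-closed trione 16 (not isolated)
Conditions: Mg(OMe)2 (6 equiv), MeOH, rt → 50 °C; cold 0.5 M HCl to pH 4–5
Reagents that add atoms: none
Why: Proposed new method: in methanolic Mg(OMe)2 the C4a methylene of 15, acidified directly by the C4 ketone and vinylogously through the C5=C6 enol ether by the C7 ketone, is ionised and adds to the lactone carbonyl C8a, the tetrahedral adduct expels the side-chain alkoxide to give trione 16, and 16 enolises irreversibly to the phenol 17. The closest known reaction type is the Mg(OMe)2-mediated Claisen cyclisation of 3,5,7-triketo esters to acylphloroglucinols; new here are the methyl enol ether at C5 and the γ-lactone as acyl donor, which also frees the carbinol by acyl–oxygen cleavage. Ring A closes in the 6-exo-trig mode (enolate carbon C4a onto C8a, forming the C4a–C8a bond). No stereocentre is formed: the R carbinol centre has no bond made or broken, and the epimeric C8 becomes aromatic. The step needs Claisen over aldol closure and C4a cis to C7: attack of C8 on C4 gives a quaternary adduct that cannot aromatise and reverts, the benzylic carbon is far less acidic than C4a and its target C7 is a hindered vinylogous ester carbonyl tied up in the magnesium chelate, and the enol-ether geometry equilibrates through the delocalised C4a anion so that the cis form is drained. Magnesium chelation of the 1,3-dioxygen units is expected to hold C4a near C8a, and the aryl allyl ether and the alkenes are inert to methoxide.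

**Step 11**
Reactants: 17
Product: 19 3-[4-(allyloxy)phenyl]-7-hydroxy-8-[(2R)-2-hydroxy-3-methylbut-3-en-1-yl]-5-methoxy-6-(3-methylbut-2-en-1-yl)-4H-chromen-4-one, via enaminone 18 (not isolated)
Conditions: Me2NCH(OMe)2 (3 equiv), THF, 60 °C; then MeOH, AcOH (cat.), rt
Reagents that add atoms: N,N-dimethylformamide dimethyl acetal, COC(OC)N(C)C
Why: Aminomethylenation of the benzylic methylene by the amide acetal gives enaminone 18, whose β-carbon is attacked by the 8a-OH (the only hydroxyl ortho to the ketone, since O5 is methylated) with loss of Me2NH; this is the standard deoxybenzoin-to-isoflavone closure.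

**Step 12**
Reactants: 19
Product: 20 7-hydroxy-8-[(2R)-2-hydroxy-3-methylbut-3-en-1-yl]-3-(4-hydroxyphenyl)-5-methoxy-6-(3-methylbut-2-en-1-yl)-4H-chromen-4-one (CNP0324832.1)
Conditions: Pd(PPh3)4 (5 mol %), morpholine, THF, rt
Reagents that add atoms: none
Why: Tsuji–Trost deallylation of the aryl allyl ether by zerovalent palladium with morpholine as allyl acceptor; the prenyl groups and the unactivated allylic alcohol should not ionise.

**Compound list**

1 | methyl acetoacetate | CC(=O)CC(=O)OC | starting material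
2 | prenyl bromide (1-bromo-3-methylbut-2-ene) | CC(C)=CCBr | starting material
3 | methyl 2-acetyl-5-methylhex-4-enoate (racemic) | CC(=O)C(CC=C(C)C)C(=O)OC | intermediate
4 | methyl (2E)-3-methoxy-2-(3-methylbut-2-en-1-yl)but-2-enoate | C/C(OC)=C(/CC=C(C)C)C(=O)OC | intermediate
5 | (2E)-3-methoxy-2-(3-methylbut-2-en-1-yl)but-2-enoic acid | C/C(OC)=C(/CC=C(C)C)C(=O)O | intermediate
6 | (R)-5-oxotetrahydrofuran-2-carboxylic acid | OC(=O)[C@H]1CCC(=O)O1 | starting material
7 | (2R)-5-oxotetrahydrofuran-2-carbonyl chloride (not isolated) | O=C(Cl)[C@H]1CCC(=O)O1 | intermediate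
8 | (5R)-5-acetyldihydrofuran-2(3H)-one | CC(=O)[C@H]1CCC(=O)O1 | intermediate
9 | (5R)-5-(prop-1-en-2-yl)dihydrofuran-2(3H)-one | C=C(C)[C@H]1CCC(=O)O1 | intermediate
10 | (2E)-3-methoxy-2-(3-methylbut-2-en-1-yl)but-2-enoyl chloride (not isolated) | C/C(OC)=C(/CC=C(C)C)C(=O)Cl | intermediate
11 | (5R)-3-[(2E)-3-methoxy-2-(3-methylbut-2-en-1-yl)but-2-enoyl]-5-(prop-1-en-2-yl)dihydrofuran-2(3H)-one (C3 epimers) | C=C(C)[C@H]1CC(C(=O)/C(CC=C(C)C)=C(/OC)C)C(=O)O1 | intermediate
12 | 4-hydroxyphenylacetic acid | OC(=O)Cc1ccc(O)cc1 | starting material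
13 | allyl [4-(allyloxy)phenyl]acetate | C=CCOC(=O)Cc1ccc(OCC=C)cc1 | intermediate
14 | 2-[4-(allyloxy)phenyl]-N-methoxy-N-methylacetamide | CON(C)C(=O)Cc1ccc(OCC=C)cc1 | intermediate
15 | (5R)-3-{(2E)-6-[4-(allyloxy)phenyl]-3-methoxy-2-(3-methylbut-2-en-1-yl)-5-oxohex-2-enoyl}-5-(prop-1-en-2-yl)dihydrofuran-2(3H)-one (C3 epimers; key-step precursor) | C=C(C)[C@H]1CC(C(=O)/C(CC=C(C)C)=C(/OC)CC(=O)Cc2ccc(OCC=C)cc2)C(=O)O1 | intermediate
16 | 4-{[4-(allyloxy)phenyl]acetyl}-2-[(2R)-2-hydroxy-3-methylbut-3-en-1-yl]-5-methoxy-6-(3-methylbut-2-en-1-yl)cyclohex-5-ene-1,3-dione (not isolated) | C=C(C)[C@H](O)CC1C(=O)C(CC=C(C)C)=C(OC)C(C(=O)Cc2ccc(OCC=C)cc2)C1=O | intermediate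
17 | 2-[4-(allyloxy)phenyl]-1-{2,4-dihydroxy-3-[(2R)-2-hydroxy-3-methylbut-3-en-1-yl]-6-methoxy-5-(3-methylbut-2-en-1-yl)phenyl}ethanone | C=C(C)[C@H](O)Cc1c(O)c(CC=C(C)C)c(OC)c(C(=O)Cc2ccc(OCC=C)cc2)c1O | intermediate
18 | 2-[4-(allyloxy)phenyl]-1-{2,4-dihydroxy-3-[(2R)-2-hydroxy-3-methylbut-3-en-1-yl]-6-methoxy-5-(3-methylbut-2-en-1-yl)phenyl}-3-(dimethylamino)prop-2-en-1-one (not isolated) | C=C(C)[C@H](O)Cc1c(O)c(CC=C(C)C)c(OC)c(C(=O)C(=CN(C)C)c2ccc(OCC=C)cc2)c1O | intermediate
19 | 3-[4-(allyloxy)phenyl]-7-hydroxy-8-[(2R)-2-hydroxy-3-methylbut-3-en-1-yl]-5-methoxy-6-(3-methylbut-2-en-1-yl)-4H-chromen-4-one | C=C(C)[C@H](O)Cc1c(O)c(CC=C(C)C)c(OC)c2c(=O)c(-c3ccc(OCC=C)cc3)coc12 | intermediate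
20 | 7-hydroxy-8-[(2R)-2-hydroxy-3-methylbut-3-en-1-yl]-3-(4-hydroxyphenyl)-5-methoxy-6-(3-methylbut-2-en-1-yl)-4H-chromen-4-one | C=C(C)[C@H](O)Cc1c(O)c(CC=C(C)C)c(OC)c2c(=O)c(-c3ccc(O)cc3)coc12 | target

**Totals**

Total step count: 12. Longest linear sequence: 8 steps (steps 1, 2, 3, 6, 9, 10, 11, 12).

**Steps most likely to fail**

1. Step 10 (proposed new method). What may go wrong: loss of chemoselectivity, with the benzylic or the C8 carbanion closing by aldol addition instead of C4a closing by Claisen; cleavage of the β-keto lactone by methoxide (retro-Claisen); cyclodehydration of the masked triketone to a 4-pyranone during handling. The fallback gives up the folding and builds ring A on a symmetric arene by directed ortho-metalation, using known reactions only. It sets out from prenyl bromide 2 and amide 14 and comes back at 17.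
   - Commercial 5-methoxyresorcinol is converted with MOMCl and i-Pr2NEt into 5-methoxy-1,3-bis(methoxymethoxy)benzene F1.
   - Lithiation between the two MOM ethers (n-BuLi, THF, 0 °C), transmetalation with CuBr·SMe2 and alkylation with 2 should give 5-methoxy-1,3-bis(methoxymethoxy)-2-(3-methylbut-2-en-1-yl)benzene F2.
   - Shi epoxidation (D-fructose-derived ketone, KHSO5, pH 10.5) should give (3R)-3-[4-methoxy-2,6-bis(methoxymethoxy)benzyl]-2,2-dimethyloxirane F3.
   - Base-induced epoxide-to-allylic-alcohol isomerisation with Et2Al(TMP) should give (2R)-1-[4-methoxy-2,6-bis(methoxymethoxy)phenyl]-3-methylbut-3-en-2-ol F4, with the C–O bond at the stereocentre untouched.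
   - TBSCl and imidazole give tert-butyl{[(2R)-1-[4-methoxy-2,6-bis(methoxymethoxy)phenyl]-3-methylbut-3-en-2-yl]oxy}dimethylsilane F5.
   - A second lithiation (n-BuLi, TMEDA) at either of the two equivalent positions between OMe and OMOM, then CuBr·SMe2 and 2, gives tert-butyl{[(2R)-1-[4-methoxy-2,6-bis(methoxymethoxy)-3-(3-methylbut-2-en-1-yl)phenyl]-3-methylbut-3-en-2-yl]oxy}dimethylsilane F6.
   - Lithiation of the last ring hydrogen and addition to 14 gives 2-[4-(allyloxy)phenyl]-1-{3-[(2R)-2-(tert-butyldimethylsilyloxy)-3-methylbut-3-en-1-yl]-6-methoxy-2,4-bis(methoxymethoxy)-5-(3-methylbut-2-en-1-yl)phenyl}ethanone F7.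
   - HCl in MeOH removes the two MOM groups and the silyl ether to give 17.
   - The symmetry of F1 takes over the regiocontrol that the chain sequence provides in the main route.

2. Step 9. What may go wrong: quenching of the dianion by proton transfer from the benzylic CH2 of the amide before acyl substitution occurs, returning 11. The fallback replaces acyl substitution by aldol addition followed by oxidation. It sets out from 14 and 11 and comes back at 15.
   - Amide 14 is reduced with LiAlH4 (THF, −78 → 0 °C) to [4-(allyloxy)phenyl]acetaldehyde F8.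
   - F8 is added at −78 °C to the dianion of 11; carbonyl addition to an aldehyde is far faster than substitution at an amide. This should give (5R)-3-{(2E)-6-[4-(allyloxy)phenyl]-5-hydroxy-3-methoxy-2-(3-methylbut-2-en-1-yl)hex-2-enoyl}-5-(prop-1-en-2-yl)dihydrofuran-2(3H)-one F9.
   - Dess–Martin periodinane buffered with NaHCO3 oxidises F9 to 15.

3. Step 11. What may go wrong: O-methylation of the acidic 7-OH by the amide acetal, or acetal exchange at the secondary alcohol that consumes reagent and stalls the condensation. The fallback uses Claisen formylation and cyclodehydration, with no alkylating agent present. It sets out from 17 and comes back at 19.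
   - With ethyl formate and NaH (excess, THF, 0 °C → rt) the benzylic methylene of 17 is C-formylated, and the formyl ketone closes to 3-[4-(allyloxy)phenyl]-2,7-dihydroxy-8-[(2R)-2-hydroxy-3-methylbut-3-en-1-yl]-5-methoxy-6-(3-methylbut-2-en-1-yl)-2,3-dihydro-4H-chromen-4-one F10.
   - Warm AcOH dehydrates F10 to 19.

**Further compounds**

F1 | step 10 | 5-methoxy-1,3-bis(methoxymethoxy)benzene | COCOc1cc(OC)cc(OCOC)c1
F2 | step 10 | 5-methoxy-1,3-bis(methoxymethoxy)-2-(3-methylbut-2-en-1-yl)benzene | COCOc1cc(OC)cc(OCOC)c1CC=C(C)C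
F3 | step 10 | (3R)-3-[4-methoxy-2,6-bis(methoxymethoxy)benzyl]-2,2-dimethyloxirane | COCOc1cc(OC)cc(OCOC)c1C[C@H]1OC1(C)C
F4 | step 10 | (2R)-1-[4-methoxy-2,6-bis(methoxymethoxy)phenyl]-3-methylbut-3-en-2-ol | COCOc1cc(OC)cc(OCOC)c1C[C@@H](O)C(C)=C
F5 | step 10 | tert-butyl{[(2R)-1-[4-methoxy-2,6-bis(methoxymethoxy)phenyl]-3-methylbut-3-en-2-yl]oxy}dimethylsilane | COCOc1cc(OC)cc(OCOC)c1C[C@@H](O[Si](C)(C)C(C)(C)C)C(C)=C
F6 | step 10 | tert-butyl{[(2R)-1-[4-methoxy-2,6-bis(methoxymethoxy)-3-(3-methylbut-2-en-1-yl)phenyl]-3-methylbut-3-en-2-yl]oxy}dimethylsilane | COCOc1c(CC=C(C)C)c(OC)cc(OCOC)c1C[C@@H](O[Si](C)(C)C(C)(C)C)C(C)=C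
F7 | step 10 | 2-[4-(allyloxy)phenyl]-1-{3-[(2R)-2-(tert-butyldimethylsilyloxy)-3-methylbut-3-en-1-yl]-6-methoxy-2,4-bis(methoxymethoxy)-5-(3-methylbut-2-en-1-yl)phenyl}ethanone | COCOc1c(CC=C(C)C)c(OC)c(C(=O)Cc2ccc(OCC=C)cc2)c(OCOC)c1C[C@@H](O[Si](C)(C)C(C)(C)C)C(C)=C
F8 | step 9 | [4-(allyloxy)phenyl]acetaldehyde | O=CCc1ccc(OCC=C)cc1
F9 | step 9 | (5R)-3-{(2E)-6-[4-(allyloxy)phenyl]-5-hydroxy-3-methoxy-2-(3-methylbut-2-en-1-yl)hex-2-enoyl}-5-(prop-1-en-2-yl)dihydrofuran-2(3H)-one | C=C(C)[C@H]1CC(C(=O)/C(CC=C(C)C)=C(/OC)CC(O)Cc2ccc(OCC=C)cc2)C(=O)O1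
F10 | step 11 | 3-[4-(allyloxy)phenyl]-2,7-dihydroxy-8-[(2R)-2-hydroxy-3-methylbut-3-en-1-yl]-5-methoxy-6-(3-methylbut-2-en-1-yl)-2,3-dihydro-4H-chromen-4-one | C=C(C)[C@H](O)Cc1c(O)c(CC=C(C)C)c(OC)c2c1OC(O)C(c1ccc(OCC=C)cc1)C2=O
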